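I began with the leftover: even at full speed, dissolving brings 50.9% of the charge into solution in 30 s, so solid G stays over in every flask and keeps feeding J.

    J + L → L + Q (k1 = 120 M⁻¹ s⁻¹, Ea1 = 36.0 kJ mol⁻¹)
    G ⇌ J, rate k2*(cs2 - [J]) while solid is left; crystals form when [J] > cs2 (cs2 = 0.63 M, k2 = 0.035 s⁻¹)
    Q → X (k3 = 0.027 s⁻¹, Ea3 = 101 kJ mol⁻¹)
    Q ⇌ D (K4 = 4.9, k4 = 0.015 s⁻¹, Ea4 = 110 kJ mol⁻¹, ΔH4 = −20.0 kJ mol⁻¹)
    J → Z (k5 = 1.0 s⁻¹, Ea5 = 98.0 kJ mol⁻¹)
    (constants at 90 °C)

all flasks: G 1.3 M; L 0.25 mol%; time 30 s

|  | temperature |
|---|---|
| green | 115 °C |
| red | 90 °C |
| blue | 65 °C |
| violet | 40 °C |

- solid, in amounts per volume of the solution: G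
- all constants are for 90 °C and move with temperature by the activation energies and enthalpies
- at the start none of G is in solution
- what has only dissolved of G counts as not reacted

* the best flask by amount of Q, in percent of the G charged; "all alike" if 1.5 percentage points covers them all (green / red / blue / violet / all alike)
* amount of Q at the end, in percent of the G charged, green
* amount of Q at the end, in percent of the G charged, red
* amount of Q at the end, in percent of the G charged, blue
* amount of Q at the end, in percent of the G charged, violet

1. Dissolved J leaves either with L to Q or on its own to Z, and both rates hold the same J, so when I divided one by the other, J and time dropped out. In blue the step to Q ran at 0.162 s⁻¹ and the step to Z at 0.0908 s⁻¹, which gave 64.0%, the branch share, the fraction of what leaves J that goes to Q; its ratio is what chemists call a selectivity factor.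

2. The step to Z has the steeper temperature dependence, so I expected the share to climb on cooling, and it came to 9.41% in green, 28.1% in red and 91.2% in violet.

3. Multiplying the feed by the share, I committed to Q of 4.79% in green, 14.3% in red, 32.6% in blue and 46.4% in violet, which put violet on top.

4. The weak link was the feed, which I had passed straight through J, whereas J must first fill, and what stands in it slows the dissolving. In violet the two leaving rates are 0.0581 s⁻¹ to Q and 0.00562 s⁻¹ to Z. The filling time is one over the sum of the rate constants that act on J, dissolving included, and it came to 3.48 s in blue but 10.1 s in violet, which is longer.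

5. Scaling the feed by the part of that sum which leaves J, and by the part of the run after filling, left 39.5% passed through in blue and 21.8% in violet.

6. Applying the share, and letting Q decay to X and D for half the run, I reached 24.0% in blue and 19.8% in violet, so blue moved ahead, with red and green still behind.

The forecast read 0.545% for green, 7.87% for red, 24.2% for blue and 20.3% for violet, with the words “Blue is best”.

The flasks ended with Q at 0.545% in green, 7.87% in red, 24.2% in blue and 20.3% in violet, so blue was best.

In blue, solid G kept dissolving, standing at 76.9% after 15.0 s and 54.6% after 30.0 s, while J held at 5.82% and then 5.90% and the steps to Q and Z drew on it side by side. Of what had left J in blue, Q with its products X and D made 64.0%, against a branch share of 64.0%. In the neighbour of blue with 0.52 M of G, L falls with G, so the share comes to 41.6%, and that flask held Q at 33.6% and Z at 49.3%, the same count giving 41.6%.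

All constants are made up; the run is a simulation.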